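## Structural features

24 is a linear pentamer of benzene rings A to E joined only by four diaryl ether oxygens; it has no carbon–carbon bond between rings and no stereocentre, so no adjacent stereocentres need to be considered. Ring A is a 2,4,6-trihydroxyphenyl group on the C1 oxygen of ring B; ring B has CH at C2, hydroxyls at C3, C4 and C5 and the ring C oxygen at C6; ring C is bound at C1, has hydroxyls at C3 and C5 and carries the ring D oxygen at C4; ring D repeats the pattern of ring B (ether at C1, CH at C2, hydroxyls at C3 to C5, ether at C6); ring E is a 3,4,5-trihydroxyphenyl group on the C6 oxygen of ring D. Each ether oxygen is bound on one side to a carbon flanked by two oxygenated ortho carbons (ring A C1, ring B C6, ring C C4, ring D C6), and the A–B and C–D ethers have a third ortho oxygen on the other side, so these two links are the most crowded. The fourteen free hydroxyls, arranged as phloroglucinol, pyrogallol and para-dioxygenated arrays, make the free compound very easily oxidised, above all in base; aryloxyquinones (vinylogous esters), hydroquinones and terminal ynol ethers met on the way are also delicate. The real difficulty is the regiocontrolled construction of the pentaoxygenated rings B and D, where C1 and C6 must end as ethers to two different aryl groups and C3 to C5 as hydroxyls, together with the formation of the crowded ethers. The key step exploits the fact that in ring D the four contiguous oxygenated carbons C3 to C6 (C3 and C6 para) map onto the four carbons of a squarate, while C1 (bearing the ring C oxygen) and C2 (CH) are the two carbons of an ethynyl ether on the C4 oxygen of ring C. Ring B stands in the same relation to ring A.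

## Logic of the disconnections

24 to 23. The fourteen O–CH3 bonds are cut last. One robust protecting group that survives organolithium, copper, cobalt and hydrogenation steps keeps the oxidation-prone polyphenol masked throughout, and the methoxy groups brought in by 1 fall in the same operation. The forward step must cleave fourteen methyl ethers without touching the four diaryl ether bonds.

23 to 21 and 22. The bond between the C6 oxygen of ring D and C1 of ring E is cut on the ring E side. That carbon has two ortho hydrogens, so all the steric burden lies on the phenol, and 22 is a simple symmetric aryl halide. The forward step must arylate a phenol flanked by a methoxy and an aryloxy group.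

21 to 20 to 19. The O–CH3 bond at C3 of ring D is cut and the ring is taken back to the quinone oxidation level. This reveals the para pair C3/C6 as the two carbonyl carbons of a quinone. The forward steps are a reduction and a site-selective methylation that must distinguish the hydroxyl next to C2–H from the one buried between C5–OMe and the C1 aryloxy group.

19 to 18 and 3 (3 from 1). The C2–C3 and C1–C6 bonds of ring D are cut. This removes a whole ring, makes the crowded C–D ether a simple O-functionalisation of a phenol, and reduces ring D to a symmetric four-carbon unit, so no regiochemical question arises in the ring construction. The forward step needs a metallacycle that accepts an ynol ether faster than the ynol ether decomposes. 3 is prepared and freed of phosphine beforehand, since free PPh3 would attack the quinone.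

18 to 16 to 15 and 5. The triple bond is traced to a 1,2-dichlorovinyl ether and the O–C(sp2) bond to the phenol. The dichlorovinyl ether is a stable, purifiable store of the sensitive ynol ether. The forward steps need a phenoxide addition and a double elimination/exchange that must be faster than ring lithiation.

15 to 14 to 11 and 13 (13 from 12). The benzyl O–CH2 bond and the bond between the C6 oxygen of ring B and C1 of ring C are cut. As for ring E, the aryl halide partner is unhindered. Benzyl is the only group that has to be removed selectively in the presence of methyl ethers.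

11 to 10 to 9 to 8 and 3. Ring B is taken apart exactly as ring D (O–CH3 at C3, redox, C2–C3 and C1–C6). This gives one repeated module, and the key step and its follow-up are rehearsed on small, cheap material.

8 to 6 to 4 and 5. The ethynyl ether of ring A is traced to the phenol as above.

## Other disconnections considered

Alternative 1: Ring D is cut at C1–O (to ring C) and C6–O(H) at once, leading to 3,4,5-trimethoxybenzyne A4 and the ring C phenol 4-(benzyloxy)-2,6-dimethoxyphenol A2. In the forward sense, iodine–magnesium exchange on 2-iodo-3,4,5-trimethoxyphenyl 4-chlorobenzenesulfonate A3 and loss of sulfonate give A4. The magnesium salt of A2 adds at the aryne carbon of A4 remote from the neighbouring methoxy group, and the carbon–magnesium bond so formed is borylated and oxidised to give the ring C–D phenol A1.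
- In its favour: two adjacent C–O bonds are made in one flask, the crowded C–D ether comes from a very reactive electrophile, and A1 has only the C6 hydroxyl free, so neither reduction nor selective methylation is needed.
- Against it here: regiocontrol rests on the inductive effect of one methoxy group, and any reversed addition would put the hydroxyl on the wrong carbon in an isomer that is hard to remove. The magnesium salt of the di-ortho-substituted A2 is a weak nucleophile towards A4, and the carbon–magnesium bond formed can be protonated by unreacted A2. The ring A–B part would then have to be attached after debenzylation of A1.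
- Comparison: on differentiating the C3 and C6 oxygens and on step count (about three operations per ring against five) this alternative is the better one. On regiochemical certainty the chosen plan is better, because its four-carbon unit is symmetric and only one quinone can form. Mechanistically both stretch known reactivity to a new partner, so the risk is comparable.

Alternative 2: Ring B is cut at C6–C1, leading to a 4-(2-aryloxyvinyl)cyclobutenone. In the forward sense, (Z)-2-(2,4,6-trimethoxyphenoxy)vinyllithium A7 adds to 1, and the tertiary alkoxide oxygen is methylated to give the racemic cyclobutenone A6. Thermolysis of A6 brings about electrocyclic opening of the four-membered ring, 6π electrocyclisation forming C6–C1, and tautomerisation to the ring A–B phenol A5, which is the same compound as 11.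
- In its favour: it is metal-free and fully regiospecific, it uses 1 as well, and only the C6 hydroxyl is free, so the selectivity question of step 6 disappears.
- Against it: A7 can lose phenoxide by β-elimination, the alkoxide oxygen must be methylated cleanly, and for ring D the corresponding vinyllithium would have to be made on the valuable ring A–B–C fragment, where the chosen plan needs only a neutral alkyne.
- Comparison: for ring B this route is equal in length to steps 2 to 6 and better in site control, and it could replace them. For ring D the cobalt route is the gentler one for the large fragment. Both build the same bonds around the same four-carbon unit.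

Alternative 3: The three C–O bonds at C2, C4 and C6 of ring A are cut back to formyl groups. The A–B ether then comes from nucleophilic aromatic substitution of the ring B–C–D–E phenol A11 on 2-fluorobenzene-1,3,5-tricarbaldehyde A10, giving the trialdehyde A9. Peracid and then base carry out three aryl migrations and formate cleavages to give A8.
- In its favour: the most crowded type of ether is made by substitution on a strongly activated ring, and the migrations are of a well-understood kind for ortho/para-oxygenated benzaldehydes.
- Against it here: in the chosen plan ring A enters as purchasable 4 and its ether is never made by coupling, so the problem this cut solves does not arise. The peracid would meet four electron-rich polymethoxy rings, A8 is a free phloroglucinol that must still pass through the final demethylation, and A10 and A11 have to be made first.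
- Comparison: structurally it leaves the hard rings B and D untouched. On mechanistic precedent it is the equal of the chosen plan. On step economy it is worse, since it adds late steps without removing any.

Key step: step 12

Assumption: 12, 22, ClCo(PPh3)3, 3,4,5-trimethoxyphenol and 3,4,5-trimethoxyphenylboronic acid are taken as catalogue chemicals; 24 has no stereocentre, so no configuration has to be set; the cobalt complexes are neutral, and in their SMILES the donor bonds from phosphorus and nitrogen are written as ordinary bonds with balancing formal charges.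

## Route

Step 1
Reactants: 1 dimethyl squarate
Product: 3 chloro(dimethylglyoxime)(2,3-dimethoxymaleoyl)(pyridine)cobalt, via bis(triphenylphosphine) maleoylcobalt chloride 2 (not isolated)
Conditions: ClCo(PPh3)3, PhH, rt; then dimethylglyoxime, pyridine, rt; precipitate and wash free of PPh3
Reagents that add atoms: chlorotris(triphenylphosphine)cobalt Cl[Co-3]([P+](c1ccccc1)(c1ccccc1)c1ccccc1)([P+](c1ccccc1)(c1ccccc1)c1ccccc1)[P+](c1ccccc1)(c1ccccc1)c1ccccc1; dimethylglyoxime CC(=NO)C(C)=NO; pyridine c1ccncc1
Why: Oxidative addition of monovalent cobalt into the bond between the two carbonyl carbons of a cyclobutenedione is the established entry to maleoyl metallacycles of trivalent cobalt. Ligand exchange gives the octahedral, storable dimethylglyoxime form, which reacts with alkynes under mild Lewis-acid promotion and is free of PPh3 that would add to the quinones made later.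

Step 2
Reactants: 4 2,4,6-trimethoxyphenol; 5 trichloroethylene
Product: 6 2-{[(E)-1,2-dichloroethenyl]oxy}-1,3,5-trimethoxybenzene
Conditions: K2CO3, DMF, 70 °C, N2
Reagents that add atoms: none
Why: Base-mediated addition of a phenoxide to dichloroacetylene, formed and consumed in solution from trichloroethylene, is the standard route to aryl 1,2-dichlorovinyl ethers; anti addition gives the E isomer, whose geometry is lost in the next step.

Step 3
Reactants: 6 2-{[(E)-1,2-dichloroethenyl]oxy}-1,3,5-trimethoxybenzene
Product: 8 2-(ethynyloxy)-1,3,5-trimethoxybenzene, via lithium acetylide 7 (not isolated)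
Conditions: n-BuLi (2.2 equiv), THF, −78 to −40 °C; H2O, −78 °C; rapid filtration through basic alumina, used at once
Reagents that add atoms: none
Why: Dehydrochlorination by the first equivalent of n-BuLi and chlorine–lithium exchange by the second give 7, and protonation releases the terminal ynol ether (the usual dichlorovinyl ether route to ynol ethers). At −78 °C this should outrun ring lithiation, and the two ortho methoxy groups shield the product.

Step 4
Reactants: 8 2-(ethynyloxy)-1,3,5-trimethoxybenzene; 3 chloro(dimethylglyoxime)(2,3-dimethoxymaleoyl)(pyridine)cobalt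
Product: 9 2,3-dimethoxy-5-(2,4,6-trimethoxyphenoxy)-1,4-benzoquinone
Conditions: 3 (1.5 equiv), CoCl2 (anhydrous), 4 Å MS, ClCH2CH2Cl, rt to 60 °C, Ar
Reagents that add atoms: none
Why: This is the cobalt-mediated maleoyl–alkyne benzoquinone annulation of the key step, rehearsed on the small ring A ynol ether. The mirror symmetry of the dimethoxymaleoyl unit makes the sense of insertion irrelevant, and ring B emerges as its 1,4-benzoquinone.

Step 5
Reactants: 9 2,3-dimethoxy-5-(2,4,6-trimethoxyphenoxy)-1,4-benzoquinone
Product: 10 2,3-dimethoxy-5-(2,4,6-trimethoxyphenoxy)benzene-1,4-diol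
Conditions: Na2S2O4, EtOAc/H2O, rt, Ar
Reagents that add atoms: none
Why: Two-electron reduction of a 1,4-benzoquinone by dithionite in a two-phase system is fast and clean; it also turns the nucleophile-sensitive aryloxyquinone into an ordinary diaryl ether.

Step 6
Reactants: 10 2,3-dimethoxy-5-(2,4,6-trimethoxyphenoxy)benzene-1,4-diol
Product: 11 2,3,4-trimethoxy-6-(2,4,6-trimethoxyphenoxy)phenol
Conditions: MeI (1.05 equiv), K2CO3, acetone, 0 °C to rt, Ar
Reagents that add atoms: iodomethane CI
Why: Williamson methylation with one equivalent of MeI should favour the hydroxyl flanked by OMe and H over the one buried between OMe and the bulky 2,6-dimethoxyaryloxy group, which leaves the ring B C6 hydroxyl free.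

Step 7
Reactants: 12 4-bromo-2,6-dimethoxyphenol
Product: 13 2-(benzyloxy)-5-bromo-1,3-dimethoxybenzene
Conditions: BnBr, K2CO3, DMF, rt
Reagents that add atoms: benzyl bromide BrCc1ccccc1
Why: Williamson benzylation of a phenol; benzyl is the one group that can later be removed without touching methyl ethers.

Step 8
Reactants: 11 2,3,4-trimethoxy-6-(2,4,6-trimethoxyphenoxy)phenol; 13 2-(benzyloxy)-5-bromo-1,3-dimethoxybenzene
Product: 14 2-(benzyloxy)-1,3-dimethoxy-5-[2,3,4-trimethoxy-6-(2,4,6-trimethoxyphenoxy)phenoxy]benzene
Conditions: CuI (10 mol%), picolinic acid (20 mol%), K3PO4, DMSO, 100 °C, Ar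
Reagents that add atoms: none
Why: Ligand-accelerated Ullmann diaryl ether synthesis with monovalent copper and picolinic acid is the system suited to di-ortho-substituted phenols. The bromide has two ortho hydrogens, so all the hindrance lies on the nucleophile.

Step 9
Reactants: 14 2-(benzyloxy)-1,3-dimethoxy-5-[2,3,4-trimethoxy-6-(2,4,6-trimethoxyphenoxy)phenoxy]benzene
Product: 15 2,6-dimethoxy-4-[2,3,4-trimethoxy-6-(2,4,6-trimethoxyphenoxy)phenoxy]phenol
Conditions: H2 (1 atm), Pd/C, EtOAc/MeOH, rt
Reagents that add atoms: none
Why: Hydrogenolysis of a benzyl aryl ether; methyl and diaryl ethers are inert to these conditions.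

Step 10
Reactants: 15 2,6-dimethoxy-4-[2,3,4-trimethoxy-6-(2,4,6-trimethoxyphenoxy)phenoxy]phenol; 5 trichloroethylene
Product: 16 2-{[(E)-1,2-dichloroethenyl]oxy}-1,3-dimethoxy-5-[2,3,4-trimethoxy-6-(2,4,6-trimethoxyphenoxy)phenoxy]benzene
Conditions: K2CO3, DMF, 70 °C, N2
Reagents that add atoms: none
Why: Same phenoxide addition to in situ dichloroacetylene as in step 2; the reacting phenol has the same 2,6-dimethoxy environment as 4.

Step 11
Reactants: 16 2-{[(E)-1,2-dichloroethenyl]oxy}-1,3-dimethoxy-5-[2,3,4-trimethoxy-6-(2,4,6-trimethoxyphenoxy)phenoxy]benzene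
Product: 18 2-(ethynyloxy)-1,3-dimethoxy-5-[2,3,4-trimethoxy-6-(2,4,6-trimethoxyphenoxy)phenoxy]benzene, via lithium acetylide 17 (not isolated)
Conditions: n-BuLi (2.2 equiv), THF, −78 °C; H2O, −78 °C; rapid filtration through basic alumina, used at once
Reagents that add atoms: none
Why: Same dehydrochlorination and chlorine–lithium exchange as in step 3, followed by protonation of 17; low temperature and exact stoichiometry should keep the oxygen-flanked ring positions from being lithiated.

Step 12
Reactants: 18 2-(ethynyloxy)-1,3-dimethoxy-5-[2,3,4-trimethoxy-6-(2,4,6-trimethoxyphenoxy)phenoxy]benzene; 3 chloro(dimethylglyoxime)(2,3-dimethoxymaleoyl)(pyridine)cobalt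
Product: 19 5-{2,6-dimethoxy-4-[2,3,4-trimethoxy-6-(2,4,6-trimethoxyphenoxy)phenoxy]phenoxy}-2,3-dimethoxy-1,4-benzoquinone
Conditions: 3 (1.5 equiv), CoCl2 (anhydrous), 4 Å MS, ClCH2CH2Cl, rt to 60 °C, Ar
Reagents that add atoms: none
Why: In 3 trivalent cobalt sits between the two acyl carbons that become C3 and C6 of ring D, and loss of pyridine to CoCl2 opens a coordination site. The electron-rich triple bond of 18 binds there and inserts into one cobalt–acyl bond, forming C2–C3 or C1–C6 and enlarging the metallacycle to seven members. Carbon–carbon reductive elimination then forms the second bond and closes the six-membered ring D as its 1,4-benzoquinone, releasing monovalent cobalt; the ring is therefore closed by reductive elimination from a cobaltacycle, in an overall [4+2] union of the four-carbon maleoyl unit with the two alkyne carbons. The closest known reaction type is the benzoquinone synthesis from cyclobutenedione-derived maleoylcobalt complexes and alkynes, alkoxyalkynes included; an aryloxyalkyne with the dimethoxy complex is a new combination within that class and is rehearsed in step 4. No stereocentre is formed. Regioselectivity is not required, because the dimethoxymaleoyl unit is mirror-symmetric and both senses of insertion give 19. Chemoselectivity is required: insertion must outrun oligomerisation or hydration of the ynol ether and displacement of the aryloxy group from the quinone. It should be secured by the donor strength of the ynol ether towards the electrophilic cobalt acyl, the shielding of its oxygen by two ortho methoxy groups, the excess of 3, and the exclusion of water, PPh3 and other nucleophiles.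

Step 13
Reactants: 19 5-{2,6-dimethoxy-4-[2,3,4-trimethoxy-6-(2,4,6-trimethoxyphenoxy)phenoxy]phenoxy}-2,3-dimethoxy-1,4-benzoquinone
Product: 20 5-{2,6-dimethoxy-4-[2,3,4-trimethoxy-6-(2,4,6-trimethoxyphenoxy)phenoxy]phenoxy}-2,3-dimethoxybenzene-1,4-diol
Conditions: Na2S2O4, EtOAc/H2O, rt, Ar
Reagents that add atoms: none
Why: Dithionite reduction of the quinone as in step 5; the crude hydroquinone is carried on without exposure to air.

Step 14
Reactants: 20 5-{2,6-dimethoxy-4-[2,3,4-trimethoxy-6-(2,4,6-trimethoxyphenoxy)phenoxy]phenoxy}-2,3-dimethoxybenzene-1,4-diol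
Product: 21 6-{2,6-dimethoxy-4-[2,3,4-trimethoxy-6-(2,4,6-trimethoxyphenoxy)phenoxy]phenoxy}-2,3,4-trimethoxyphenol
Conditions: MeI (1.05 equiv), K2CO3, acetone, 0 °C to rt, Ar
Reagents that add atoms: iodomethane CI
Why: Site-selective Williamson methylation as in step 6: the ring D C3 hydroxyl (next to C2–H) should react in preference to the C6 hydroxyl, which lies between OMe and the ring C aryloxy group.

Step 15
Reactants: 21 6-{2,6-dimethoxy-4-[2,3,4-trimethoxy-6-(2,4,6-trimethoxyphenoxy)phenoxy]phenoxy}-2,3,4-trimethoxyphenol; 22 5-iodo-1,2,3-trimethoxybenzene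
Product: 23 5-(6-{2,6-dimethoxy-4-[2,3,4-trimethoxy-6-(2,4,6-trimethoxyphenoxy)phenoxy]phenoxy}-2,3,4-trimethoxyphenoxy)-1,2,3-trimethoxybenzene
Conditions: CuI (10 mol%), picolinic acid (20 mol%), K3PO4, DMSO, 90 °C, Ar
Reagents that add atoms: none
Why: Ullmann diaryl ether synthesis as in step 8, here with the more reactive aryl iodide, which again has two ortho hydrogens.

Step 16
Reactants: 23 5-(6-{2,6-dimethoxy-4-[2,3,4-trimethoxy-6-(2,4,6-trimethoxyphenoxy)phenoxy]phenoxy}-2,3,4-trimethoxyphenoxy)-1,2,3-trimethoxybenzene
Product: 24 5-(6-{2,6-dihydroxy-4-[2,3,4-trihydroxy-6-(2,4,6-trihydroxyphenoxy)phenoxy]phenoxy}-2,3,4-trihydroxyphenoxy)benzene-1,2,3-triol (CNP0273977.0)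
Conditions: BBr3 (excess), CH2Cl2, −78 °C to rt; degassed MeOH/H2O, Ar; reversed-phase purification
Reagents that add atoms: none
Why: Lewis-acid ether cleavage: boron binds each methoxy oxygen and bromide attacks the methyl carbon, while the diaryl ether oxygens carry no sp3 carbon and are left intact. Excess reagent and oxygen-free work-up are needed for fourteen cleavages and an oxidation-prone product.

## Compound list

1 | dimethyl squarate (3,4-dimethoxycyclobut-3-ene-1,2-dione) | COC1=C(OC)C(=O)C1=O | starting material
2 | chloro(2,3-dimethoxymaleoyl)bis(triphenylphosphine)cobalt (trivalent cobalt metallacycle, not isolated) | COC1=C(OC)C(=O)[Co-2](Cl)([P+](c2ccccc2)(c2ccccc2)c2ccccc2)([P+](c2ccccc2)(c2ccccc2)c2ccccc2)C1=O | intermediate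
3 | chloro(dimethylglyoxime)(2,3-dimethoxymaleoyl)(pyridine)cobalt (trivalent cobalt metallacycle) | CC1=[N+](O)[Co-3]2(Cl)([n+]3ccccc3)([N+](O)=C1C)C(=O)C(OC)=C(OC)C2=O | intermediate
4 | 2,4,6-trimethoxyphenol | COc1cc(OC)c(O)c(OC)c1 | starting material
5 | trichloroethylene | ClC=C(Cl)Cl | starting material
6 | 2-{[(E)-1,2-dichloroethenyl]oxy}-1,3,5-trimethoxybenzene | COc1cc(OC)c(O/C(Cl)=C\Cl)c(OC)c1 | intermediate
7 | lithium (2,4,6-trimethoxyphenoxy)acetylide (not isolated) | [Li]C#COc1c(OC)cc(OC)cc1OC | intermediate
8 | 2-(ethynyloxy)-1,3,5-trimethoxybenzene | C#COc1c(OC)cc(OC)cc1OC | intermediate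
9 | 2,3-dimethoxy-5-(2,4,6-trimethoxyphenoxy)-1,4-benzoquinone | COC1=C(OC)C(=O)C(Oc2c(OC)cc(OC)cc2OC)=CC1=O | intermediate
10 | 2,3-dimethoxy-5-(2,4,6-trimethoxyphenoxy)benzene-1,4-diol | COc1c(O)cc(Oc2c(OC)cc(OC)cc2OC)c(O)c1OC | intermediate
11 | 2,3,4-trimethoxy-6-(2,4,6-trimethoxyphenoxy)phenol | Oc1c(OC)c(OC)c(OC)cc1Oc1c(OC)cc(OC)cc1OC | intermediate
12 | 4-bromo-2,6-dimethoxyphenol | COc1cc(Br)cc(OC)c1O | starting material
13 | 2-(benzyloxy)-5-bromo-1,3-dimethoxybenzene | COc1cc(Br)cc(OC)c1OCc1ccccc1 | intermediate
14 | 2-(benzyloxy)-1,3-dimethoxy-5-[2,3,4-trimethoxy-6-(2,4,6-trimethoxyphenoxy)phenoxy]benzene | COc1cc(Oc2c(OC)c(OC)c(OC)cc2Oc2c(OC)cc(OC)cc2OC)cc(OC)c1OCc1ccccc1 | intermediate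
15 | 2,6-dimethoxy-4-[2,3,4-trimethoxy-6-(2,4,6-trimethoxyphenoxy)phenoxy]phenol | COc1cc(Oc2c(OC)c(OC)c(OC)cc2Oc2c(OC)cc(OC)cc2OC)cc(OC)c1O | intermediate
16 | 2-{[(E)-1,2-dichloroethenyl]oxy}-1,3-dimethoxy-5-[2,3,4-trimethoxy-6-(2,4,6-trimethoxyphenoxy)phenoxy]benzene | COc1cc(Oc2c(OC)c(OC)c(OC)cc2Oc2c(OC)cc(OC)cc2OC)cc(OC)c1O/C(Cl)=C\Cl | intermediate
17 | lithium acetylide of the ring A–B–C ynol ether (not isolated) | [Li]C#COc1c(OC)cc(Oc2c(OC)c(OC)c(OC)cc2Oc2c(OC)cc(OC)cc2OC)cc1OC | intermediate
18 | 2-(ethynyloxy)-1,3-dimethoxy-5-[2,3,4-trimethoxy-6-(2,4,6-trimethoxyphenoxy)phenoxy]benzene | C#COc1c(OC)cc(Oc2c(OC)c(OC)c(OC)cc2Oc2c(OC)cc(OC)cc2OC)cc1OC | intermediate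
19 | 5-{2,6-dimethoxy-4-[2,3,4-trimethoxy-6-(2,4,6-trimethoxyphenoxy)phenoxy]phenoxy}-2,3-dimethoxy-1,4-benzoquinone | COC1=C(OC)C(=O)C(Oc2c(OC)cc(Oc3c(OC)c(OC)c(OC)cc3Oc3c(OC)cc(OC)cc3OC)cc2OC)=CC1=O | intermediate
20 | 5-{2,6-dimethoxy-4-[2,3,4-trimethoxy-6-(2,4,6-trimethoxyphenoxy)phenoxy]phenoxy}-2,3-dimethoxybenzene-1,4-diol | COc1c(O)cc(Oc2c(OC)cc(Oc3c(OC)c(OC)c(OC)cc3Oc3c(OC)cc(OC)cc3OC)cc2OC)c(O)c1OC | intermediate
21 | 6-{2,6-dimethoxy-4-[2,3,4-trimethoxy-6-(2,4,6-trimethoxyphenoxy)phenoxy]phenoxy}-2,3,4-trimethoxyphenol | Oc1c(OC)c(OC)c(OC)cc1Oc1c(OC)cc(Oc2c(OC)c(OC)c(OC)cc2Oc2c(OC)cc(OC)cc2OC)cc1OC | intermediate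
22 | 5-iodo-1,2,3-trimethoxybenzene | COc1cc(I)cc(OC)c1OC | starting material
23 | 5-(6-{2,6-dimethoxy-4-[2,3,4-trimethoxy-6-(2,4,6-trimethoxyphenoxy)phenoxy]phenoxy}-2,3,4-trimethoxyphenoxy)-1,2,3-trimethoxybenzene (tetradeca-O-methyl ether of 24) | COc1cc(Oc2c(OC)c(OC)c(OC)cc2Oc2c(OC)cc(Oc3c(OC)c(OC)c(OC)cc3Oc3c(OC)cc(OC)cc3OC)cc2OC)cc(OC)c1OC | intermediate
24 | 5-(6-{2,6-dihydroxy-4-[2,3,4-trihydroxy-6-(2,4,6-trihydroxyphenoxy)phenoxy]phenoxy}-2,3,4-trihydroxyphenoxy)benzene-1,2,3-triol (CNP0273977.0) | Oc1cc(O)c(Oc2cc(O)c(O)c(O)c2Oc2cc(O)c(Oc3cc(O)c(O)c(O)c3Oc3cc(O)c(O)c(O)c3)c(O)c2)c(O)c1 | target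

## Step count and least certain steps

Total step count: 16. Longest linear sequence: 14 steps (from 4 through steps 2 to 6 and 8 to 16); steps 1 and 7 are side branches.

Step 12 (key step). The most likely failure is consumption of the ynol ether by oligomerisation or hydration before it inserts, or sluggish insertion into the electron-rich dimethoxymaleoyl complex. Loss of the aryloxy group from the product quinone by addition–elimination is also possible. The same risk is met first, on cheap material, in step 4. The fallback sets out from 15 and returns at 21, bypassing steps 10 to 14. Commercial 3,4,5-trimethoxyphenol is iodinated next to the hydroxyl with N-iodosuccinimide to give 2-iodo-3,4,5-trimethoxyphenol F1, which is converted with 4-chlorobenzenesulfonyl chloride and Et3N into 2-iodo-3,4,5-trimethoxyphenyl 4-chlorobenzenesulfonate F2. 15 is deprotonated with i-PrMgCl; F2 undergoes iodine–magnesium exchange with i-PrMgCl at −78 °C and, on warming in the presence of the magnesium phenoxide, loses the sulfonate to give 3,4,5-trimethoxybenzyne F3. The phenoxide oxygen adds at the aryne carbon remote from the methoxy group, and B(OMe)3 followed by H2O2/NaOH turns the resulting carbon–magnesium bond into the hydroxyl, which gives 21.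

Step 11. Likely failures are competing deprotonation of the oxygen-flanked ring positions by n-BuLi, and hydration or oligomerisation of the terminal ynol ether during isolation (step 3 carries the same risk on small scale). The fallback sets out from 16 and returns at 18. 17 is generated as before but quenched with Me3SiCl to give {[2,6-dimethoxy-4-(2,3,4-trimethoxy-6-(2,4,6-trimethoxyphenoxy)phenoxy)phenoxy]ethynyl}trimethylsilane F4, which should tolerate chromatography and storage. Immediately before step 12 the silyl group is removed with Bu4NF/AcOH in THF at 0 °C, and the solution of 18 is used directly.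

Step 14. Likely failures are insufficient discrimination between the two hydroxyls (methylation at the hindered oxygen or double methylation) and re-oxidation of the hydroquinone in base; step 6 tests the same selectivity first. The fallback sets out from 20 and returns at 24. The less hindered hydroxyl is silylated with t-BuMe2SiCl/imidazole at 0 °C, a reaction governed much more strongly by sterics, to give the mono-silyl ether F5. The remaining hindered phenol is arylated at room temperature by Chan–Lam coupling with 3,4,5-trimethoxyphenylboronic acid (Cu(OAc)2, divalent copper, pyridine, 4 Å MS, CH2Cl2, air) to give the silylated pentamer F6. Bu4NF removes the silyl group to give the monophenol F7, and BBr3 as in step 16 then gives 24.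

Step 15. Likely failure is low conversion, because the phenoxide is di-ortho-substituted and both partners are electron-rich, with slow oxidative degradation of the phenoxide at 90 °C (step 8 carries the same risk). The fallback sets out from 21 and 22 and returns at 23. 22 is oxidised with mCPBA in the presence of TsOH and 1,3,5-trimethoxybenzene to give (3,4,5-trimethoxyphenyl)(2,4,6-trimethoxyphenyl)iodonium tosylate F8. The potassium phenoxide of 21 (t-BuOK, THF, rt to 40 °C) is then arylated by F8 without metal, by ligand coupling at trivalent iodine, in which the more electron-rich 2,4,6-trimethoxyphenyl group stays on iodine; this gives 23.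

Step 16. Likely failures are incomplete cleavage of the fourteen methyl ethers as partly cleaved borates precipitate, and oxidative darkening of the polyphenol during work-up and purification. The fallback sets out from 23 and returns at 24. After the BBr3 treatment the crude product is acetylated without purification (Ac2O, pyridine) to give the tetradecaacetate F9, which can be purified on silica and separated from under-cleaved material. Acid-catalysed methanolysis (AcCl in MeOH, Ar) then releases 24 under non-oxidising conditions.

## Further compounds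

F1 | step 12 | 2-iodo-3,4,5-trimethoxyphenol | COc1cc(O)c(I)c(OC)c1OC
F2 | step 12 | 2-iodo-3,4,5-trimethoxyphenyl 4-chlorobenzenesulfonate | COc1cc(OS(=O)(=O)c2ccc(Cl)cc2)c(I)c(OC)c1OC
F3 | step 12 | 3,4,5-trimethoxybenzyne (1,2-didehydro-3,4,5-trimethoxybenzene) | COC1=CC#CC(OC)=C1OC
F4 | step 11 | {[2,6-dimethoxy-4-(2,3,4-trimethoxy-6-(2,4,6-trimethoxyphenoxy)phenoxy)phenoxy]ethynyl}trimethylsilane | C[Si](C)(C)C#COc1c(OC)cc(Oc2c(OC)c(OC)c(OC)cc2Oc2c(OC)cc(OC)cc2OC)cc1OC
F5 | step 14 | mono-tert-butyldimethylsilyl ether of 20 at the ring D C3 oxygen | COc1c(O[Si](C)(C)C(C)(C)C)cc(Oc2c(OC)cc(Oc3c(OC)c(OC)c(OC)cc3Oc3c(OC)cc(OC)cc3OC)cc2OC)c(O)c1OC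
F6 | step 14 | F5 carrying the 3,4,5-trimethoxyphenyl group on the ring D C6 oxygen | COc1c(O[Si](C)(C)C(C)(C)C)cc(Oc2c(OC)cc(Oc3c(OC)c(OC)c(OC)cc3Oc3c(OC)cc(OC)cc3OC)cc2OC)c(Oc2cc(OC)c(OC)c(OC)c2)c1OC
F7 | step 14 | pentamer with free ring D C3 hydroxyl and thirteen methyl ethers | COc1c(O)cc(Oc2c(OC)cc(Oc3c(OC)c(OC)c(OC)cc3Oc3c(OC)cc(OC)cc3OC)cc2OC)c(Oc2cc(OC)c(OC)c(OC)c2)c1OC
F8 | step 15 | (3,4,5-trimethoxyphenyl)(2,4,6-trimethoxyphenyl)iodonium tosylate | COc1cc([I+]c2c(OC)cc(OC)cc2OC)cc(OC)c1OC.Cc1ccc(S(=O)(=O)[O-])cc1
F9 | step 16 | tetradecaacetate of 24 | CC(=O)Oc1cc(OC(C)=O)c(Oc2cc(OC(C)=O)c(OC(C)=O)c(OC(C)=O)c2Oc2cc(OC(C)=O)c(Oc3cc(OC(C)=O)c(OC(C)=O)c(OC(C)=O)c3Oc3cc(OC(C)=O)c(OC(C)=O)c(OC(C)=O)c3)c(OC(C)=O)c2)c(OC(C)=O)c1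
A1 | alternative 1 | 6-[4-(benzyloxy)-2,6-dimethoxyphenoxy]-2,3,4-trimethoxyphenol (ring C–D phenol) | Oc1c(OC)c(OC)c(OC)cc1Oc1c(OC)cc(OCc2ccccc2)cc1OC
A2 | alternative 1 | 4-(benzyloxy)-2,6-dimethoxyphenol | COc1cc(OCc2ccccc2)cc(OC)c1O
A3 | alternative 1 | 2-iodo-3,4,5-trimethoxyphenyl 4-chlorobenzenesulfonate | COc1cc(OS(=O)(=O)c2ccc(Cl)cc2)c(I)c(OC)c1OC
A4 | alternative 1 | 3,4,5-trimethoxybenzyne | COC1=CC#CC(OC)=C1OC
A5 | alternative 2 | 2,3,4-trimethoxy-6-(2,4,6-trimethoxyphenoxy)phenol (ring A–B phenol) | Oc1c(OC)c(OC)c(OC)cc1Oc1c(OC)cc(OC)cc1OC
A6 | alternative 2 | racemic 2,3,4-trimethoxy-4-[(Z)-2-(2,4,6-trimethoxyphenoxy)ethenyl]cyclobut-2-en-1-one | COC1=C(OC)C(OC)(/C=C\Oc2c(OC)cc(OC)cc2OC)C1=O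
A7 | alternative 2 | (Z)-2-(2,4,6-trimethoxyphenoxy)vinyllithium | [Li]/C=C\Oc1c(OC)cc(OC)cc1OC
A8 | alternative 3 | pentamer with ring A as free triol and rings B to E methylated | Oc1cc(O)c(Oc2cc(OC)c(OC)c(OC)c2Oc2cc(OC)c(Oc3cc(OC)c(OC)c(OC)c3Oc3cc(OC)c(OC)c(OC)c3)c(OC)c2)c(O)c1
A9 | alternative 3 | ring A trialdehyde of the methylated pentamer | O=Cc1cc(C=O)c(Oc2cc(OC)c(OC)c(OC)c2Oc2cc(OC)c(Oc3cc(OC)c(OC)c(OC)c3Oc3cc(OC)c(OC)c(OC)c3)c(OC)c2)c(C=O)c1
A10 | alternative 3 | 2-fluorobenzene-1,3,5-tricarbaldehyde | O=Cc1cc(C=O)c(F)c(C=O)c1
A11 | alternative 3 | ring B–C–D–E phenol with free ring B C1 hydroxyl | Oc1cc(OC)c(OC)c(OC)c1Oc1cc(OC)c(Oc2cc(OC)c(OC)c(OC)c2Oc2cc(OC)c(OC)c(OC)c2)c(OC)c1
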